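## Retrosynthetic overview

- Ring A is C1 (OH), C2 (Br), C3 (Br), C4 (H), C5 (Br), C6 (O-aryl). Ring B is C1′ (O), C2′ (Br), C3′ (H), C4′ (Br), C5′ (H), C6′ (H). The last operation frees the C1 hydroxyl from its methyl ether.
- Feature used: the segment C2′(Br)–C3′(H)–C4′(Br)–C5′(H) of ring B matches C3–C6 of 3,5-dibromo-2-pyrone atom for atom. The remaining pair C1′–C6′ is an ethynyl group on the ring A oxygen.
- Key disconnection: C1′–C2′ and C5′–C6′, by [4+2] cycloaddition of the aryl ethynyl ether with the pyrone and then loss of CO2. Ring A is carried in complete, and ring B is the only ring formed.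
- Ethynyl ether ⇐ bromovinyl ether ⇐ vinyl ether ⇐ 2-bromoethyl ether ⇐ 3,4,6-tribromo-2-methoxyphenol ⇐ 3-bromo-2-methoxyphenol ⇐ 2,6-dibromoanisole. Pyrone ⇐ coumalic acid.

Key step: step 8

Remark on the chemistry: from compound 5 onward ring A holds three C–Br bonds and one acidic C–H between two of them, so alkyllithium reagents are excluded after step 1. The ethynyl ether is therefore made by bromination and two dehydrobrominations of a vinyl ether, not from a 1,2-dichlorovinyl ether and n-BuLi.

## Route

Step 1
Reactants: 1 2,6-dibromoanisole
Product: 4 3-bromo-2-methoxyphenol, via aryllithium 2 (not isolated), via lithium aryltrimethoxyborate 3 (not isolated)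
Conditions: n-BuLi (1.0 equiv), THF, −78 °C; B(OMe)3, −78 °C → rt; AcOH, 30% aq H2O2, 0 °C → rt
Reagents that add atoms: hydrogen peroxide, OO (phenol oxygen of 4); n-butyllithium, [Li]CCCC (lithium of 2 and 3); trimethyl borate, COB(OC)OC (borate unit of 3)
Why: Bromine–lithium exchange at one of two equivalent C–Br bonds gives an aryllithium with no ortho halogen (no aryne pathway), and borate trapping followed by peroxide-induced 1,2-aryl migration (boronate oxidation) converts C–Li into C–OH.

Step 2
Reactants: 4 3-bromo-2-methoxyphenol
Product: 5 3,4,6-tribromo-2-methoxyphenol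
Conditions: Br2 (2.1 equiv), AcOH, rt
Reagents that add atoms: bromine, BrBr
Why: Electrophilic aromatic bromination is directed by the free OH, the strongest donor, to its open para (C4) and ortho (C6) positions, while the methoxy group, twisted between two ortho neighbours, cannot activate C5.

Step 3
Reactants: 5 3,4,6-tribromo-2-methoxyphenol; 6 1,2-dibromoethane
Product: 7 1,2,5-tribromo-4-(2-bromoethoxy)-3-methoxybenzene
Conditions: K2CO3, 6 (5 equiv), MeCN, reflux
Reagents that add atoms: none
Why: This is a Williamson ether synthesis (SN2) of the acidic, hindered phenoxide on an unhindered primary bromide, and the excess of 6 suppresses double alkylation.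

Step 4
Reactants: 7 1,2,5-tribromo-4-(2-bromoethoxy)-3-methoxybenzene
Product: 8 1,2,5-tribromo-4-(ethenyloxy)-3-methoxybenzene
Conditions: KOtBu (1.3 equiv), THF, 0 °C
Reagents that add atoms: none
Why: E2 dehydrobromination of a 2-aryloxyethyl bromide with a bulky alkoxide is the standard route to aryl vinyl ethers, and in THF at 0 °C KOtBu should leave the aryl bromides and the lone ring proton untouched.

Step 5
Reactants: 8 1,2,5-tribromo-4-(ethenyloxy)-3-methoxybenzene
Product: 10 1,2,5-tribromo-4-[(2-bromoethenyl)oxy]-3-methoxybenzene, via 1,2-dibromoethyl ether 9 (not isolated)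
Conditions: Br2 (1.0 equiv), CH2Cl2, −78 °C; then DBU (1.5 equiv), −78 °C → rt
Reagents that add atoms: bromine, BrBr
Why: Electrophilic addition of bromine to the enol ether double bond (ring A is too deactivated to compete), followed by amidine-induced loss of the labile α-bromide as HBr, is the bromination–dehydrobromination sequence used for 2-bromo enol ethers, and both alkene isomers lead on to 11.

Step 6
Reactants: 10 1,2,5-tribromo-4-[(2-bromoethenyl)oxy]-3-methoxybenzene
Product: 11 1,2,5-tribromo-4-(ethynyloxy)-3-methoxybenzene
Conditions: KOtBu (2.0 equiv), THF, −40 → 0 °C; pH 7 buffer; short plug of basic alumina, used at once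
Reagents that add atoms: none
Why: Base-induced 1,2-elimination of HBr from a bromo enol ether is the classical entry to aryloxyacetylenes and uses no halogen–metal exchange reagent, so the three aryl bromides should survive.

Step 7
Reactants: 12 coumalic acid
Product: 13 3,5-dibromo-2H-pyran-2-one
Conditions: NBS (2.5 equiv), n-Bu4NBr (cat.), CHCl3, 50 °C
Reagents that add atoms: N-bromosuccinimide, O=C1CCC(=O)N1Br
Why: Hunsdiecker-type bromodecarboxylation at C5 together with electrophilic bromination at C3, the two nucleophilic positions of the 2-pyrone ring, is the established one-flask preparation of this pyrone.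

Step 8
Reactants: 11 1,2,5-tribromo-4-(ethynyloxy)-3-methoxybenzene; 13 3,5-dibromo-2H-pyran-2-one
Product: 15 1,2,5-tribromo-4-(2,4-dibromophenoxy)-3-methoxybenzene, via bridged lactone 14 (not isolated)
Conditions: 13 (2 equiv), BHT (cat.), PhMe, 110 °C, N2, slow addition of 11
Reagents that add atoms: none
Why: The electron-poor diene C3=C4–C5=C6 of 13 and the oxygen-polarised triple bond of 11 combine in a concerted but asynchronous inverse-electron-demand Diels–Alder reaction, in which the nucleophilic terminal carbon of 11 bonds ahead to C6, the 1,6-acceptor position of the dienoate, and the oxygen-bearing carbon closes onto C3. The bridged dienyl lactone 14 cannot persist at this temperature and loses CO2 by retro-[4+2], so ring B is closed by an intermolecular [4+2] annulation (C1′–C2′ and C5′–C6′) and aromatised in the same operation. The closest known reaction type is the pyrone–alkyne cycloaddition/decarboxylation route to benzenes, supported by the cycloadditions of this pyrone with enol ethers, which place the donor-bearing carbon next to C3. No stereocentre remains, because the two bridgehead centres of racemic 14 vanish with CO2. The only selectivity needed is regiochemical (2′,4′- and not 3′,5′-dibromo), and it is secured by pairing the largest HOMO coefficient of the ynol ether (terminal carbon) with the largest LUMO coefficient of the pyrone (C6). The electron-poor, doubly ortho-substituted aryl group should restrain self-condensation of 11, slow addition into excess 13 keeps its concentration low, and no C–O bond has to be made at the crowded ring A oxygen.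

Step 9
Reactants: 15 1,2,5-tribromo-4-(2,4-dibromophenoxy)-3-methoxybenzene
Product: 17 2,3,5-tribromo-6-(2,4-dibromophenoxy)phenol, via aryloxydibromoborane 16 (not isolated)
Conditions: BBr3 (2 equiv), CH2Cl2, −78 °C → rt; then H2O, 0 °C
Reagents that add atoms: boron tribromide, BrB(Br)Br (BBr2 group of 16 only)
Why: In this Lewis acid-mediated aryl methyl ether cleavage BBr3 binds the methoxy oxygen, bromide attacks the methyl carbon (SN2) and water hydrolyses 16 to the phenol, while the diaryl ether (no sp3 carbon on oxygen) and the aryl bromides are inert.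

## Compound list

1 | 2,6-dibromoanisole | COc1c(Br)cccc1Br | starting material
2 | (3-bromo-2-methoxyphenyl)lithium | [Li]c1cccc(Br)c1OC | intermediate (not isolated)
3 | lithium (3-bromo-2-methoxyphenyl)trimethoxyborate | [Li+].COc1c(Br)cccc1[B-](OC)(OC)OC | intermediate (not isolated)
4 | 3-bromo-2-methoxyphenol | COc1c(O)cccc1Br | intermediate
5 | 3,4,6-tribromo-2-methoxyphenol | COc1c(Br)c(Br)cc(Br)c1O | intermediate
6 | 1,2-dibromoethane | BrCCBr | starting material
7 | 1,2,5-tribromo-4-(2-bromoethoxy)-3-methoxybenzene | COc1c(Br)c(Br)cc(Br)c1OCCBr | intermediate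
8 | 1,2,5-tribromo-4-(ethenyloxy)-3-methoxybenzene | COc1c(Br)c(Br)cc(Br)c1OC=C | intermediate
9 | 1,2,5-tribromo-4-(1,2-dibromoethoxy)-3-methoxybenzene (racemic) | COc1c(Br)c(Br)cc(Br)c1OC(Br)CBr | intermediate (not isolated)
10 | 1,2,5-tribromo-4-[(2-bromoethenyl)oxy]-3-methoxybenzene (expected as an E/Z mixture, Z isomer drawn) | COc1c(Br)c(Br)cc(Br)c1O/C=C\Br | intermediate
11 | 1,2,5-tribromo-4-(ethynyloxy)-3-methoxybenzene | COc1c(Br)c(Br)cc(Br)c1OC#C | intermediate (key-step precursor)
12 | coumalic acid (2-oxo-2H-pyran-5-carboxylic acid) | O=C(O)C1=COC(=O)C=C1 | starting material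
13 | 3,5-dibromo-2H-pyran-2-one | O=C1OC=C(Br)C=C1Br | intermediate (key-step precursor)
14 | 4,7-dibromo-5-(3,4,6-tribromo-2-methoxyphenoxy)-2-oxabicyclo[2.2.2]octa-5,7-dien-3-one (racemic, one enantiomer drawn) | O=C1O[C@@H]2C=C(Oc3c(Br)cc(Br)c(Br)c3OC)[C@@]1(Br)C=C2Br | intermediate (not isolated)
15 | 1,2,5-tribromo-4-(2,4-dibromophenoxy)-3-methoxybenzene | COc1c(Br)c(Br)cc(Br)c1Oc1ccc(Br)cc1Br | intermediate (key-step product)
16 | dibromo[2,3,5-tribromo-6-(2,4-dibromophenoxy)phenoxy]borane | BrB(Br)Oc1c(Br)c(Br)cc(Br)c1Oc1ccc(Br)cc1Br | intermediate (not isolated)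
17 | 2,3,5-tribromo-6-(2,4-dibromophenoxy)phenol | Oc1c(Br)c(Br)cc(Br)c1Oc1ccc(Br)cc1Br | target

## Step count and risks

Total step count: 9. Longest linear sequence: 8 (steps 1–6, 8, 9). Step 7 is the convergent branch.

**Step 8.**
- What may go wrong: the tribromoaryloxy group is only a modest donor, so the cycloaddition may be slower than thermal self-condensation of the ynol ether. A late, weakly polarised transition state could also erode the regiocontrol.
- Fallback (sets out from 5, comes back at 15): the diaryl ether bond is made directly by metal-free O-arylation.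
  - 1,3-Dibromobenzene is treated with iodosyl sulfate (I2, KIO3, conc. H2SO4) and then NaCl to give bis(2,4-dibromophenyl)iodonium chloride F1.
  - The sodium salt of 5 (NaOH, H2O–dioxane, 80 °C) binds to iodine. Ligand coupling at trivalent iodine then transfers one 2,4-dibromophenyl group to oxygen, a process that tolerates two ortho substituents on the phenoxide.
  - This gives 15, which goes on to step 9.

**Step 6.**
- What may go wrong: the well-stabilised aryloxide may leave in place of bromide, which fragments the ether back to the phenoxide. Reversible deprotonation of C4–H of ring A may start bromine migration. The terminal ynol ether may hydrate or oligomerise during isolation.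
- Fallback (sets out from 10, comes back at 15): the free alkyne is never made, and 10 serves as its synthetic equivalent.
  - Heating 10 with 13 in xylene should give, in the regiochemical sense shown by other enol ethers, 4,6,7-tribromo-5-(3,4,6-tribromo-2-methoxyphenoxy)-2-oxabicyclo[2.2.2]oct-7-en-3-one F2.
  - Further heating expels CO2 to give 1,2,5-tribromo-3-methoxy-4-[(2,4,6-tribromocyclohexa-2,4-dien-1-yl)oxy]benzene F3.
  - DBU then removes HBr (allylic bromide at C6′, proton at C1′), which aromatises ring B to 15.

**Step 5.**
- What may go wrong: the α-bromo ether may hydrolyse or quaternise the amidine before it eliminates. The elimination may also favour the alkene geometry that can only undergo slow syn elimination in step 6.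
- Fallback (sets out from 5, comes back at 10): no α-bromo ether is involved, and steps 3 and 4 are no longer needed.
  - DABCO-catalysed conjugate addition of 5 to tert-butyl propiolate (CH2Cl2, rt) gives tert-butyl (E)-3-(3,4,6-tribromo-2-methoxyphenoxy)prop-2-enoate F4.
  - TFA in CH2Cl2 removes the tert-butyl group without exposing the vinylogous carbonate to hydroxide. This gives (E)-3-(3,4,6-tribromo-2-methoxyphenoxy)prop-2-enoic acid F5.
  - Hunsdiecker-type bromodecarboxylation (NBS, cat. Et3N, CH2Cl2) then gives 10, which re-enters at step 6.

## Further compounds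

F1 | step 8 | bis(2,4-dibromophenyl)iodonium chloride | [Cl-].Brc1ccc([I+]c2ccc(Br)cc2Br)c(Br)c1
F2 | step 6 | 4,6,7-tribromo-5-(3,4,6-tribromo-2-methoxyphenoxy)-2-oxabicyclo[2.2.2]oct-7-en-3-one (racemic, mixture of diastereomers) | O=C1OC2C(Br)C(Oc3c(Br)cc(Br)c(Br)c3OC)C1(Br)C=C2Br
F3 | step 6 | 1,2,5-tribromo-3-methoxy-4-[(2,4,6-tribromocyclohexa-2,4-dien-1-yl)oxy]benzene (racemic, mixture of diastereomers) | BrC1C=C(Br)C=C(Br)C1Oc1c(Br)cc(Br)c(Br)c1OC
F4 | step 5 | tert-butyl (E)-3-(3,4,6-tribromo-2-methoxyphenoxy)prop-2-enoate | CC(C)(C)OC(=O)/C=C/Oc1c(Br)cc(Br)c(Br)c1OC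
F5 | step 5 | (E)-3-(3,4,6-tribromo-2-methoxyphenoxy)prop-2-enoic acid | OC(=O)/C=C/Oc1c(Br)cc(Br)c(Br)c1OC
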